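## Structural features

Atom labels: C1 is the quaternary carbon bearing CH3 and CO2CH3. C2 is the adjacent bridgehead CH, C3=C4 the ring alkene, C5=C6 the enol-ether alkene, O7 the ring oxygen and C8 the acetal CH. C9 to C12 are the chain CH, CH2, CH2, CH; C13 is the all-carbon quaternary centre and C14 the CH2 bridge.

The core is a bicyclo[3.2.1]octene built from ring C (C1, C2, C14, C13, C12) and ring D (C2, C3, C4, C5, C13, C14), with bridgeheads C2 and C13. Cyclopentane ring B (C9 to C13) is cis-fused along C12–C13. The 2-acyloxydihydropyran ring A (O7, C8, C9, C13, C5, C6) is fused along C9–C13 and C13–C5, so C13 belongs to all four rings.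

The six stereocentres (1R,2S,8S,9R,12R,13S) form the unbroken chain C8–C9–C13–C12–C1–C2. The two quaternary carbons C1 and C13 are separated only by C12. On C1 the methyl group is exo and cis to C11, and the ester is endo, directly under C3=C4.

Ring A is the fragile part. C8 is an acyloxy acetal that ionises in acid and is cleaved by nucleophiles, and C3=C4–C5=C6–O7 is a dienol ether sensitive to acid and oxidants, so both must be made last.

The real difficulty is the congested carbocycle: C12–C13 and C1–C2 must be formed next to quaternary carbons with control of four contiguous centres.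

The feature exploited is that the atoms of ring D map one to one onto a phenol. C14 is C–OH, C13 and C2 are the two ortho carbons, and C5 is a meta carbon carrying OCH3. The two-carbon bridge C12–C1 across C13 and C2 is what an alkene leaves behind after adding to the ortho positions of a phenoxenium ion. C9–C10–C11 is the tether that becomes ring B.

## Logic of the disconnections

**41 ⇒ 40 ⇒ 38 + 39.** The acyl–O bond on C8 is cut, then O7–C8. These are the two most labile bonds. Their removal opens ring A, deletes stereocentre C8 and replaces the acetal and dienol ether by two aldehydes. The forward step must enolise the C6 aldehyde towards C5, close the dienol oxygen on C8, and acylate 40 faster than any open form. C8 then follows from anomer equilibration. C9, now α to an aldehyde, is drained only through the cis isomer that can cyclise.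

**38 ⇒ 37 ⇒ 36 ⇒ 34.** The C6–O bond is cut; the C8 oxygen is kept in reduced and silylated form. Both aldehydes then come from one double oxidation, and C6–O comes from hydroboration of C5=CH2. Two sensitive aldehydes are traded for a robust diene and a silyl ether. The borane must choose the terminal alkene over C3=C4, and the oxidation must not stop at a lactol or run on to a lactone.

**34 ⇒ 33 ⇒ 32 ⇒ 31 ⇒ 30.** The C–O bonds of the ester carbon on C1 are taken back to one CH2–O bond. An ester on the alkene would switch off the key step, so the oxidation has to come afterwards. This forces the two CH2O arms to carry different silyl groups, because one ends as an acid and the other as an aldehyde. It also requires that 31 never coexist with an enone, since its endo hydroxyl sits under C3.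

**30 ⇒ 29.** C5=C6 is cut. The one carbon that the arene cannot supply is added to the C5 carbonyl. The gain is a plain enone. The demand is olefination of a neopentylic ketone, which is tolerable because that ketone cannot enolise.

**29 ⇒ 28 ⇒ 27 ⇒ 26.** A C14–O bond is put back, because C14 is the phenolic carbon. The forward steps need hydride selectivity for C14 over C5. They also need thioacylation without an alkoxide, because the ketol is a retro-aldol candidate, and a radical that is quenched before it finds the enone.

**26 ⇒ 23.** C12–C13 and C1–C2 are cut. Two rings and four stereocentres (C1, C2, C12, C13) disappear, leaving a flat arene with one stereocentre and one alkene of defined geometry. The forward step needs an electron-rich E-alkene, a free phenol, a methoxy group on C5 to end the cation, and a C9 substituent large enough to choose the arene face. C9 is the only carrier of absolute configuration.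

**23 ⇒ 21 ⇒ 20 ⇒ 19 ⇒ 17 + 18.** C12=C1 is cut. A stabilised ylide delivers the E-trisubstituted alkene together with the C1 methyl group and the future ester carbon. The demand is high E selectivity, because the alkene geometry becomes the C1 configuration.

**17 ⇒ 16 ⇒ 14 ⇒ 13 ⇒ 12 ⇒ 9 + 10.** C9–C10 is cut. Imide enolates alkylate cleanly only with activated halides. An allyl unit (C10 to C12) is therefore used and extended, instead of a complete homoallylic iodide that would react sluggishly and eliminate to a diene. The (R)-auxiliary is required for (R)-C9.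

**9 ⇒ 6 + 7; 6 ⇒ 5 ⇒ 2 + 3; 2 ⇒ 1.** N–C8 and C13–C9 are cut. The two oxygen substituents of 2 direct lithiation to the carbon between them, and 3 supplies C9 and C8 in one step.

## Other disconnections considered

**Alternative 1:** The cut runs through C9–C13 and O7–C8 (rings A and B together) and, behind them, through C3=C4 (ring D).

- *Forward step.* The monocyclic trienal A1 contains ring C only. It carries a vinyl group on C2, the enal O7=C6–C5=C13 exocyclic at C13 with a vinyl group on C5, and an E-enol isovalerate C9=C8 at the end of the chain on C12. It would be heated with catalytic Eu(fod)3, europium tris(heptafluorodimethyloctanedionate), to give the divinyl tricycle A2 by an intramolecular inverse-demand oxa-Diels–Alder reaction. Ring-closing metathesis of the two vinyl groups of A2 would finish the synthesis.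
- *In favour.* The acyloxy acetal arrives complete with the isovalerate in place. The E geometry transfers into the trans H8/H9 relation, and C8, C9 and C13 are set at once. Only one step follows. On endgame length and redox economy this is clearly better than the chosen plan, which needs twelve steps after its key step.
- *Against.* C13 is a fully substituted diene terminus and an enol ester is a far weaker donor than an enol ether, so a hindered and electronically poor pair must react on heating. A1 has easier outlets: the C5 vinyl group turns C5=C13 into part of a carbodiene, and acyl transfer is possible on the Lewis acid. A1 still holds the C1/C2/C12 triad with its quaternary carbon, a tetrasubstituted alkene and an E-enol ester, none of which the key step helps to build. The last metathesis must close a bridged ring at a dienol-ether vinyl group beside a labile acetal.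
- *Comparison.* Structurally it solves the easy ring A and leaves the hard carbocycle. Mechanistically its stereocontrol (concerted, geometry transfer) equals that of the (5+2) step, but its reactivity basis is weaker. The steps saved after the key step are likely to be spent before it.

**Alternative 2:** The two alkenes C3=C4 and C5=C6 are cut, which opens rings D and A.

- *Forward step.* The cis-bicyclo[3.3.0]octane A3 contains rings B and C. It carries the ethynyl unit C5≡C4 on C13, a vinyl group on C2, and a vinyl ester on the C8 carboxyl. It would be treated with the second-generation Grubbs catalyst (H2IMes)(PCy3)Cl2Ru=CHPh under ethylene. The alkyne becomes a butadiene, whose two ends then ring-close with the C2 vinyl group and the vinyl ester to give the enol lactone A4. Reduction with iBu2AlH and acylation would complete the target.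
- *In favour.* It is catalytic. Two rings and the conjugated diene appear in the right place in one operation, C14 never carries oxygen, and A4 is one or two steps from the target. On these points it is better than the chosen plan.
- *Against.* Vinyl esters, like vinyl ethers, convert the ruthenium alkylidene into a heteroatom-stabilised carbene of low activity, so the closure of ring A is the weakest link. The alkyne is neopentylic. The order of the three metathesis events is not controlled. The final hydride has to distinguish the enol lactone from the methyl ester.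
- *Comparison.* A3 already contains C1, C2, C9, C12 and C13, so the key step sets no stereocentre, against four in the (5+2) step. The structural burden moves entirely to the substrate. The overall step count is at best comparable.

**Alternative 3:** Only C1–C2 (ring C) is cut.

- *Forward step.* The bridged seven-membered lactone A5 has rings B and D spiro-joined at C13, a C2=C3 alkene, and C4–O esterified by the carboxyl on C1. KN(SiMe3)2 and tBuMe2SiCl would convert it into its silyl ketene acetal, which rearranges on warming to the acid A6.
- *In favour.* C1 emerges at the carboxylic acid level. C14 is never oxygenated, C3=C4 is placed by the rearrangement, and chirality passes from C4–O to C2. After esterification and desilylation, A6 would meet the chosen route at the stage of 37 (as the C5 epimer, a centre that is erased). On redox economy and on the length of the endgame it is better.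
- *Against.* A5 has five stereocentres, including the spiro quaternary C13 flanked by C5, C9 and C12, and no short access is apparent. The ketene acetal geometry is dictated by the ring and must happen to match the C1 configuration through a boat-like transition state. A quaternary carbon is formed in a strained bridged array.
- *Comparison.* Mechanistically the transfer of stereochemistry is as reliable as in the (5+2) step. However, it builds one ring and two centres, against two rings and four centres. The chosen precursor 23 has one stereocentre and an arene, so the total step count should favour the chosen plan.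

Key step: step 14

Assumption: the transient centres C14 (27, 28) and C5 (35 to 38) are drawn as expected for reagent approach on the face away from the C1–C12 bridge; both are erased later, so nothing depends on them.

## Steps

Step 1
Reactants: 1 3-methoxyphenol
Product: 2 1-methoxy-3-(methoxymethoxy)benzene
Conditions: MeOCH2Cl, iPr2NEt, CH2Cl2, 0 °C to rt
Reagents that add atoms: chloromethyl methyl ether, COCCl
Why: O-alkylation of the phenol to the MOM acetal; together with OCH3 this group directs the lithiation of step 2 and it resists every base, hydride and oxidant up to step 13.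

Step 2
Reactants: 2 1-methoxy-3-(methoxymethoxy)benzene; 3 oxirane
Product: 5 2-[2-methoxy-6-(methoxymethoxy)phenyl]ethanol, via aryllithium 4 (not isolated)
Conditions: n-BuLi, THF, 0 °C; then 3, −78 °C to rt; H2O
Reagents that add atoms: n-butyllithium, [Li]CCCC (lithium of 4 only)
Why: Directed ortho-metalation; both oxygen groups cooperate, so the proton between them (future C13) is removed, and the aryllithium opens the epoxide by SN2, bringing in C9 and C8.

Step 3
Reactants: 5 2-[2-methoxy-6-(methoxymethoxy)phenyl]ethanol
Product: 6 [2-methoxy-6-(methoxymethoxy)phenyl]acetic acid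
Conditions: TEMPO (cat.), NaClO2, NaOCl (cat.), MeCN, phosphate buffer pH 6.7, 35 °C
Reagents that add atoms: sodium chlorite, [Na+].[O-]Cl=O
Why: Nitroxyl-catalysed oxidation with chlorite as terminal oxidant takes the primary alcohol through the aldehyde to the acid near neutral pH; this spares the MOM acetal and keeps hypochlorite too low to chlorinate the electron-rich ring.

Step 4
Reactants: 6 [2-methoxy-6-(methoxymethoxy)phenyl]acetic acid; 7 (R)-4-benzyl-1,3-oxazolidin-2-one
Product: 9 (R)-4-benzyl-3-{[2-methoxy-6-(methoxymethoxy)phenyl]acetyl}-1,3-oxazolidin-2-one, via mixed pivalic anhydride 8 (not isolated)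
Conditions: tBuCOCl, Et3N, THF, −20 °C; then 7, LiCl, rt
Reagents that add atoms: pivaloyl chloride, CC(C)(C)C(=O)Cl (acyl group of 8 only)
Why: N-acylation through the mixed anhydride; LiCl and Et3N activate the oxazolidinone without strong base, and attack occurs at the less hindered arylacetyl carbonyl.

Step 5
Reactants: 9 (R)-4-benzyl-3-{[2-methoxy-6-(methoxymethoxy)phenyl]acetyl}-1,3-oxazolidin-2-one; 10 allyl iodide
Product: 12 (4R)-4-benzyl-3-{(2R)-2-[2-methoxy-6-(methoxymethoxy)phenyl]pent-4-enoyl}-1,3-oxazolidin-2-one, via sodium Z-enolate 11 (not isolated)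
Conditions: NaN(SiMe3)2, THF, −78 °C; then 10, −78 to −45 °C
Reagents that add atoms: sodium bis(trimethylsilyl)amide, [Na+].C[Si](C)(C)[N-][Si](C)(C)C (sodium of 11 only)
Why: Evans asymmetric alkylation; in the chelated Z-enolate the benzyl group of the (R)-auxiliary covers one face, so the allyl group enters from the other and sets C9 as R. An allylic halide reacts at −78 °C, whereas an unactivated homoallylic iodide would need warming and would suffer E2 loss of HI.

Step 6
Reactants: 12 (4R)-4-benzyl-3-{(2R)-2-[2-methoxy-6-(methoxymethoxy)phenyl]pent-4-enoyl}-1,3-oxazolidin-2-one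
Product: 13 (2R)-2-[2-methoxy-6-(methoxymethoxy)phenyl]pent-4-en-1-ol
Conditions: LiBH4, H2O (1 equiv), Et2O, 0 °C
Reagents that add atoms: none
Why: Reductive cleavage of the imide at the exocyclic carbonyl; the conditions are hardly basic, so the benzylic centre C9 is not epimerised, and the auxiliary is recovered.

Step 7
Reactants: 13 (2R)-2-[2-methoxy-6-(methoxymethoxy)phenyl]pent-4-en-1-ol
Product: 14 tert-butyldiphenylsilyl ether of 13
Conditions: tBuPh2SiCl, imidazole, DMF, rt
Reagents that add atoms: tert-butyl(chloro)diphenylsilane, CC(C)(C)[Si](Cl)(c1ccccc1)c1ccccc1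
Why: Silylation of the C8 oxygen; TBDPS is chosen because it outlasts the TBS group of the other arm in step 19 and because a larger C8 arm should sharpen the facial bias in step 14.

Step 8
Reactants: 14 tert-butyldiphenylsilyl ether of 13
Product: 16 (4R)-5-[(tert-butyldiphenylsilyl)oxy]-4-[2-methoxy-6-(methoxymethoxy)phenyl]pentan-1-ol, via B-alkyl-9-BBN 15 (not isolated)
Conditions: 9-BBN, THF, 0 °C to rt; then H2O2, NaOH aq, 0 °C
Reagents that add atoms: 9-borabicyclo[3.3.1]nonane, B1C2CCCC1CCC2 (boryl group of 15 only); hydrogen peroxide, OO
Why: Anti-Markovnikov hydroboration–oxidation of the only alkene puts oxygen on C12.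

Step 9
Reactants: 16 (4R)-5-[(tert-butyldiphenylsilyl)oxy]-4-[2-methoxy-6-(methoxymethoxy)phenyl]pentan-1-ol
Product: 17 (4R)-5-[(tert-butyldiphenylsilyl)oxy]-4-[2-methoxy-6-(methoxymethoxy)phenyl]pentanal
Conditions: Dess–Martin periodinane, CH2Cl2, rt
Reagents that add atoms: none
Why: Dess–Martin oxidation stops at the aldehyde; C9 is γ to the new carbonyl and cannot epimerise.

Step 10
Reactants: 17 (4R)-5-[(tert-butyldiphenylsilyl)oxy]-4-[2-methoxy-6-(methoxymethoxy)phenyl]pentanal; 18 ethyl 2-(triphenylphosphoranylidene)propanoate
Product: 19 ethyl (2E,6R)-7-[(tert-butyldiphenylsilyl)oxy]-6-[2-methoxy-6-(methoxymethoxy)phenyl]-2-methylhept-2-enoate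
Conditions: CH2Cl2, rt to 40 °C
Reagents that add atoms: none
Why: Wittig olefination with a stabilised, α-branched ylide gives the E-trisubstituted enoate (C11 cis to CH3); this geometry later becomes the C1 configuration.

Step 11
Reactants: 19 ethyl (2E,6R)-7-[(tert-butyldiphenylsilyl)oxy]-6-[2-methoxy-6-(methoxymethoxy)phenyl]-2-methylhept-2-enoate
Product: 20 (2E,6R)-7-[(tert-butyldiphenylsilyl)oxy]-6-[2-methoxy-6-(methoxymethoxy)phenyl]-2-methylhept-2-en-1-ol
Conditions: iBu2AlH, CH2Cl2, −78 °C
Reagents that add atoms: none
Why: 1,2-Reduction of the enoate to the allylic alcohol turns an electron-poor alkene into one nucleophilic enough for step 14, without touching its geometry.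

Step 12
Reactants: 20 (2E,6R)-7-[(tert-butyldiphenylsilyl)oxy]-6-[2-methoxy-6-(methoxymethoxy)phenyl]-2-methylhept-2-en-1-ol
Product: 21 tert-butyldimethylsilyl ether of 20
Conditions: tBuMe2SiCl, imidazole, CH2Cl2, rt
Reagents that add atoms: tert-butyl(chloro)dimethylsilane, CC(C)(C)[Si](C)(C)Cl
Why: Silylation; a TBS group makes this arm distinguishable from the TBDPS arm. A silyl ether, unlike an ester, has no carbonyl oxygen that could capture the C1 cation.

Step 13
Reactants: 21 tert-butyldimethylsilyl ether of 20
Product: 23 2-{(2R,5E)-7-[(tert-butyldimethylsilyl)oxy]-1-[(tert-butyldiphenylsilyl)oxy]-6-methylhept-5-en-2-yl}-3-methoxyphenol, via aryl trimethylsilyl ether 22 (not isolated)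
Conditions: Me3SiOTf, 2,2'-bipyridyl, CH2Cl2, 0 °C; then H2O
Reagents that add atoms: trimethylsilyl trifluoromethanesulfonate, C[Si](C)(C)OS(=O)(=O)C(F)(F)F (silyl group of 22 only)
Why: Silyl triflate–bipyridyl cleavage of an aryl MOM ether; the acetal is transferred to the pyridine nitrogen, the phenol appears as its labile trimethylsilyl ether, and water releases it. The medium is never protic-acidic, so the alkyl TBS and TBDPS ethers should stay.

Step 14
Reactants: 23 2-{(2R,5E)-7-[(tert-butyldimethylsilyl)oxy]-1-[(tert-butyldiphenylsilyl)oxy]-6-methylhept-5-en-2-yl}-3-methoxyphenol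
Product: 26 tricyclic enedione (rings B, C, D; ketones at C5 and C14; C3=C4; exo CH3 and endo CH2OTBS on C1; CH2OTBDPS on C9 cis to C5), via aryloxyiodane 24 (not isolated), via methyloxocarbenium acetate 25 (not isolated)
Conditions: PhI(OAc)2, (CF3)2CHOH (0.01 M), 0 °C; aq NaHCO3
Reagents that add atoms: (diacetoxyiodo)benzene, CC(=O)OI(OC(C)=O)c1ccccc1 (iodine and acetate of 24 and 25 only)
Why: Ligand exchange at trivalent iodine gives 24, whose O–I bond ionises in the strongly ionising, barely nucleophilic fluoroalcohol so that C13, C4 and C2 acquire pentadienyl-cation character; this is oxidative dearomatisation followed by cationic (5+2) cycloaddition, the reaction type known for ortho-(pent-4-enyl)phenols. Ring B closes first by 5-exo attack of the less substituted alkene carbon C12 on C13, a spiro closure that places the charge on tertiary C1. Ring C closes when C2, the δ-carbon of the methoxydienone and therefore nucleophilic, captures C1 in a second five-membered closure that also creates the bicyclo[3.2.1]octane; the charge ends on C5 as 25, which acetate demethylates to the enone. At C13 and C12 the three-atom tether allows only the cis fusion with C11 exo, at C2 the two-carbon bridge can span only one face, and at C1 suprafacial addition carries the E geometry into CH3 cis to C11 and CH2OTBS endo. The arene face is chosen by C9: with C10 standing over the ring, H9 faces the iodane-bearing oxygen on C14 and the bulky CH2OTBDPS lies beside the methoxy group, whose methyl can turn away. The step needs attack at C13 and not at C4, secured by the tether length, high dilution and the poor nucleophilicity of the solvent, and carbon capture (not oxygen capture) of the C1 cation, secured by the push of the C5 methoxy group towards C2. The minor facial isomer is opposite at C1, C2, C12 and C13, so it is a separable diastereomer and is removed here; epimerising its C9 later would produce the antipode, not the target.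

Step 15
Reactants: 26 tricyclic enedione
Product: 27 C14 alcohol (ketol; OH syn to the C1–C12 bridge)
Conditions: NaBH4 (1 equiv), MeOH/CH2Cl2, −78 °C; aq NH4Cl at −78 °C
Reagents that add atoms: none
Why: Chemoselective carbonyl reduction; the strained, non-conjugated bridge ketone is much more electrophilic than the conjugated neopentylic C5 ketone, and hydride arrives from the open enone side because the exo CH3 and C11 cover the other face. Low temperature and a cold buffered quench protect the non-enolisable 1,3-diketone from retro-Claisen cleavage and the ketol from retro-aldol opening.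

Step 16
Reactants: 27 C14 alcohol
Product: 28 O-phenyl thionocarbonate of 27
Conditions: PhOC(S)Cl, DMAP, CH2Cl2, rt
Reagents that add atoms: O-phenyl chlorothionoformate, ClC(=S)Oc1ccccc1
Why: Thioacylation under amine catalysis (first half of the Barton–McCombie deoxygenation); xanthate formation through an alkoxide is avoided because C14–O(−) is β to the C5 ketone and would break C13–C14 by retro-aldol.

Step 17
Reactants: 28 O-phenyl thionocarbonate of 27
Product: 29 tricyclic enone (C14 = CH2)
Conditions: Bu3SnH (0.3 M), AIBN (cat.), toluene, 85 °C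
Reagents that add atoms: none
Why: Barton–McCombie radical deoxygenation; the stannyl radical adds to C=S, C14–O fragments, and the bridge radical abstracts hydrogen from the stannane. The C2–C14 bond lies only about 30° out of the enone plane, so overlap for 3-exo attack on C3 is poor, and the high stannane concentration shortens the radical lifetime further.

Step 18
Reactants: 29 tricyclic enone
Product: 30 tricyclic diene (C3=C4–C5=CH2)
Conditions: Ph3PCH3Br, KOtBu, THF, 0 to 60 °C
Reagents that add atoms: methyltriphenylphosphonium bromide, C[P+](c1ccccc1)(c1ccccc1)c1ccccc1.[Br-]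
Why: Wittig methylenation adds C6; the ketone cannot enolise (C13 quaternary, C4 vinylic, γ-H on bridgehead C2), so excess ylide and heat are tolerable. The Michael acceptor is removed before the C1 arm is freed, because the endo CH2OH would lie exactly under C3 and close a five-membered oxa-Michael ring.

Step 19
Reactants: 30 tricyclic diene
Product: 31 primary alcohol on C1 (TBDPS ether retained)
Conditions: HF·pyridine, pyridine, THF, 0 °C to rt
Reagents that add atoms: none
Why: Selective desilylation; with acidic fluoride a primary TBS ether is cleaved far faster than a TBDPS ether, and the extra pyridine keeps the medium too weakly acidic to protonate the diene.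

Step 20
Reactants: 31 primary alcohol on C1
Product: 32 aldehyde on C1
Conditions: Dess–Martin periodinane, CH2Cl2, rt
Reagents that add atoms: none
Why: Dess–Martin oxidation handles neopentylic alcohols well; the aldehyde has no α-hydrogen and the s-trans diene cannot engage it.

Step 21
Reactants: 32 aldehyde on C1
Product: 33 carboxylic acid on C1
Conditions: NaClO2, NaH2PO4, 2-methylbut-2-ene (excess), tBuOH/H2O, rt
Reagents that add atoms: sodium chlorite, [Na+].[O-]Cl=O
Why: Pinnick oxidation; the large excess of scavenger alkene intercepts HOCl before it can reach the diene or start a chlorolactonisation onto C3=C4.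

Step 22
Reactants: 33 carboxylic acid on C1
Product: 34 methyl ester (diene, TBDPS ether)
Conditions: MeI, K2CO3, DMF, rt
Reagents that add atoms: iodomethane, CI
Why: Esterification by SN2 alkylation of the carboxylate, so the bond is made at the unhindered methyl carbon and not at the α-quaternary acyl carbon.

Step 23
Reactants: 34 methyl ester
Product: 36 C6 primary alcohol (H on C5 exo), via B-alkyl-9-BBN 35 (not isolated)
Conditions: 9-BBN, THF, 0 °C to rt; then H2O2, NaOH aq, 0 °C
Reagents that add atoms: 9-borabicyclo[3.3.1]nonane, B1C2CCCC1CCC2 (boryl group of 35 only); hydrogen peroxide, OO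
Why: Hydroboration–oxidation; 9-BBN strongly prefers the terminal carbon of the 1,1-disubstituted C5=C6 over the cis-disubstituted ring alkene C3=C4 and tolerates the hindered ester. Boron goes to C6 and hydrogen to C5 from the exo face, a centre that step 26 erases.

Step 24
Reactants: 36 C6 primary alcohol
Product: 37 1,5-diol (C6–OH and C8–OH)
Conditions: Bu4NF, THF, rt
Reagents that add atoms: none
Why: Fluoride desilylation; nothing base-sensitive is present and neither hydroxyl can reach the C1 ester in a small ring.

Step 25
Reactants: 37 1,5-diol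
Product: 38 1,5-dialdehyde (C6 and C8)
Conditions: (COCl)2, DMSO, CH2Cl2, −78 °C; Et3N, −78 to 0 °C
Reagents that add atoms: none
Why: Swern oxidation; both hydroxyl groups are converted into alkoxysulfonium ions at −78 °C before base is added, so no hydroxy aldehyde exists that could close to a lactol and be oxidised on to a lactone, the usual fate of 1,5-diols with slower oxidants.

Step 26
Reactants: 38 1,5-dialdehyde; 39 3-methylbutanoic anhydride
Product: 41 target CNP0315847.1, via lactol 40 (not isolated)
Conditions: Et3N, DMAP (cat.), CH2Cl2, rt; then 39, 0 °C to rt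
Reagents that add atoms: none
Why: Ring–chain tautomerism of a 1,5-dialdehyde followed by O-acylation, the way 1-O-acyl iridoid enol acetals are made; C5–H is both α to the aldehyde and allylic, so a mild amine gives the dienol, whose oxygen adds to the C8 aldehyde in a six-membered closure to 40, and DMAP-catalysed acylation removes 40 from the equilibrium. The anomers of 40 interconvert, and the one with oxygen anti to C10 (cis to H9) avoids eclipsing ring B and should be the one acylated, which sets C8 as S. C9 stays in, or returns to, the cis arrangement, because only that isomer can close.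

## Compound list

1 | 3-methoxyphenol | COc1cccc(O)c1 | starting material
2 | 1-methoxy-3-(methoxymethoxy)benzene | COCOc1cccc(OC)c1 | intermediate
3 | oxirane | C1CO1 | starting material
4 | 2-lithio-1-methoxy-3-(methoxymethoxy)benzene | [Li]c1c(OC)cccc1OCOC | intermediate
5 | 2-[2-methoxy-6-(methoxymethoxy)phenyl]ethanol | OCCc1c(OC)cccc1OCOC | intermediate
6 | [2-methoxy-6-(methoxymethoxy)phenyl]acetic acid | OC(=O)Cc1c(OC)cccc1OCOC | intermediate
7 | (R)-4-benzyl-1,3-oxazolidin-2-one | O=C1N[C@H](Cc2ccccc2)CO1 | starting material
8 | mixed anhydride of 6 and pivalic acid | CC(C)(C)C(=O)OC(=O)Cc1c(OC)cccc1OCOC | intermediate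
9 | (R)-4-benzyl-3-{[2-methoxy-6-(methoxymethoxy)phenyl]acetyl}-1,3-oxazolidin-2-one | COCOc1cccc(OC)c1CC(=O)N1[C@H](Cc2ccccc2)COC1=O | intermediate
10 | allyl iodide | C=CCI | starting material
11 | sodium Z-enolate of 9 | [Na+].[O-]/C(=C\c1c(OC)cccc1OCOC)N1[C@H](Cc2ccccc2)COC1=O | intermediate
12 | (4R)-4-benzyl-3-{(2R)-2-[2-methoxy-6-(methoxymethoxy)phenyl]pent-4-enoyl}-1,3-oxazolidin-2-one | COCOc1cccc(OC)c1[C@H](C(=O)N1[C@H](Cc2ccccc2)COC1=O)CC=C | intermediate
13 | (2R)-2-[2-methoxy-6-(methoxymethoxy)phenyl]pent-4-en-1-ol | COCOc1cccc(OC)c1[C@H](CO)CC=C | intermediate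
14 | tert-butyldiphenylsilyl ether of 13 | COCOc1cccc(OC)c1[C@H](CO[Si](c1ccccc1)(c1ccccc1)C(C)(C)C)CC=C | intermediate
15 | B-alkyl-9-BBN from 14 (boron on C12) | COCOc1cccc(OC)c1[C@H](CO[Si](c1ccccc1)(c1ccccc1)C(C)(C)C)CCCB1C2CCCC1CCC2 | intermediate
16 | (4R)-5-[(tert-butyldiphenylsilyl)oxy]-4-[2-methoxy-6-(methoxymethoxy)phenyl]pentan-1-ol | COCOc1cccc(OC)c1[C@H](CO[Si](c1ccccc1)(c1ccccc1)C(C)(C)C)CCCO | intermediate
17 | (4R)-5-[(tert-butyldiphenylsilyl)oxy]-4-[2-methoxy-6-(methoxymethoxy)phenyl]pentanal | COCOc1cccc(OC)c1[C@H](CO[Si](c1ccccc1)(c1ccccc1)C(C)(C)C)CCC=O | intermediate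
18 | ethyl 2-(triphenylphosphoranylidene)propanoate | CCOC(=O)C(C)=P(c1ccccc1)(c1ccccc1)c1ccccc1 | starting material
19 | ethyl (2E,6R)-7-[(tert-butyldiphenylsilyl)oxy]-6-[2-methoxy-6-(methoxymethoxy)phenyl]-2-methylhept-2-enoate | COCOc1cccc(OC)c1[C@H](CO[Si](c1ccccc1)(c1ccccc1)C(C)(C)C)CC/C=C(\C)C(=O)OCC | intermediate
20 | (2E,6R)-7-[(tert-butyldiphenylsilyl)oxy]-6-[2-methoxy-6-(methoxymethoxy)phenyl]-2-methylhept-2-en-1-ol | COCOc1cccc(OC)c1[C@H](CO[Si](c1ccccc1)(c1ccccc1)C(C)(C)C)CC/C=C(\C)CO | intermediate
21 | tert-butyldimethylsilyl ether of 20 | COCOc1cccc(OC)c1[C@H](CO[Si](c1ccccc1)(c1ccccc1)C(C)(C)C)CC/C=C(\C)CO[Si](C)(C)C(C)(C)C | intermediate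
22 | aryl trimethylsilyl ether of 23 | COc1cccc(O[Si](C)(C)C)c1[C@H](CO[Si](c1ccccc1)(c1ccccc1)C(C)(C)C)CC/C=C(\C)CO[Si](C)(C)C(C)(C)C | intermediate
23 | 2-{(2R,5E)-7-[(tert-butyldimethylsilyl)oxy]-1-[(tert-butyldiphenylsilyl)oxy]-6-methylhept-5-en-2-yl}-3-methoxyphenol | COc1cccc(O)c1[C@H](CO[Si](c1ccccc1)(c1ccccc1)C(C)(C)C)CC/C=C(\C)CO[Si](C)(C)C(C)(C)C | intermediate
24 | acetoxy(aryloxy)(phenyl)-λ3-iodane from 23 | CC(=O)OI(c1ccccc1)Oc1cccc(OC)c1[C@H](CO[Si](c1ccccc1)(c1ccccc1)C(C)(C)C)CC/C=C(\C)CO[Si](C)(C)C(C)(C)C | intermediate
25 | tricyclic C5 methyloxocarbenium acetate | CC(C)(C)[Si](C)(C)OC[C@]1(C)[C@@H]2C=CC(=[O+]C)[C@@]3([C@H](CO[Si](c4ccccc4)(c4ccccc4)C(C)(C)C)CC[C@@H]13)C2=O.CC(=O)[O-] | intermediate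
26 | tricyclic enedione (C5 and C14 ketones; C1, C2, C9, C12, C13 as in 41) | CC(C)(C)[Si](C)(C)OC[C@]1(C)[C@@H]2C=CC(=O)[C@@]3([C@H](CO[Si](c4ccccc4)(c4ccccc4)C(C)(C)C)CC[C@@H]13)C2=O | intermediate
27 | C14 alcohol of 26 (OH syn to the C1–C12 bridge) | CC(C)(C)[Si](C)(C)OC[C@]1(C)[C@@H]2C=CC(=O)[C@@]3([C@H](CO[Si](c4ccccc4)(c4ccccc4)C(C)(C)C)CC[C@@H]13)[C@@H]2O | intermediate
28 | O-phenyl thionocarbonate of 27 | CC(C)(C)[Si](C)(C)OC[C@]1(C)[C@@H]2C=CC(=O)[C@@]3([C@H](CO[Si](c4ccccc4)(c4ccccc4)C(C)(C)C)CC[C@@H]13)[C@@H]2OC(=S)Oc4ccccc4 | intermediate
29 | tricyclic enone (C14 = CH2) | CC(C)(C)[Si](C)(C)OC[C@]1(C)[C@@H]2C=CC(=O)[C@@]3([C@H](CO[Si](c4ccccc4)(c4ccccc4)C(C)(C)C)CC[C@@H]13)C2 | intermediate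
30 | tricyclic diene (C3=C4–C5=CH2) | CC(C)(C)[Si](C)(C)OC[C@]1(C)[C@@H]2C=CC(=C)[C@@]3([C@H](CO[Si](c4ccccc4)(c4ccccc4)C(C)(C)C)CC[C@@H]13)C2 | intermediate
31 | diene with free CH2OH on C1 | OC[C@]1(C)[C@@H]2C=CC(=C)[C@@]3([C@H](CO[Si](c4ccccc4)(c4ccccc4)C(C)(C)C)CC[C@@H]13)C2 | intermediate
32 | diene with CHO on C1 | O=C[C@]1(C)[C@@H]2C=CC(=C)[C@@]3([C@H](CO[Si](c4ccccc4)(c4ccccc4)C(C)(C)C)CC[C@@H]13)C2 | intermediate
33 | diene with CO2H on C1 | OC(=O)[C@]1(C)[C@@H]2C=CC(=C)[C@@]3([C@H](CO[Si](c4ccccc4)(c4ccccc4)C(C)(C)C)CC[C@@H]13)C2 | intermediate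
34 | diene methyl ester | COC(=O)[C@]1(C)[C@@H]2C=CC(=C)[C@@]3([C@H](CO[Si](c4ccccc4)(c4ccccc4)C(C)(C)C)CC[C@@H]13)C2 | intermediate
35 | B-alkyl-9-BBN from 34 (boron on C6) | COC(=O)[C@]1(C)[C@@H]2C=C[C@H](CB4C5CCCC4CCC5)[C@@]3([C@H](CO[Si](c4ccccc4)(c4ccccc4)C(C)(C)C)CC[C@@H]13)C2 | intermediate
36 | C6 primary alcohol (TBDPS ether on the C8 oxygen) | COC(=O)[C@]1(C)[C@@H]2C=C[C@H](CO)[C@@]3([C@H](CO[Si](c4ccccc4)(c4ccccc4)C(C)(C)C)CC[C@@H]13)C2 | intermediate
37 | 1,5-diol (C6–OH, C8–OH) | COC(=O)[C@]1(C)[C@@H]2C=C[C@H](CO)[C@@]3([C@H](CO)CC[C@@H]13)C2 | intermediate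
38 | 1,5-dialdehyde (C6, C8) | COC(=O)[C@]1(C)[C@@H]2C=C[C@H](C=O)[C@@]3([C@H](C=O)CC[C@@H]13)C2 | intermediate
39 | 3-methylbutanoic anhydride | CC(C)CC(=O)OC(=O)CC(C)C | starting material
40 | tetracyclic dienol lactol (C8–OH cis to H9) | COC(=O)[C@]1(C)[C@@H]2C=CC3=CO[C@@H](O)[C@@H]4CC[C@@H]1[C@]34C2 | intermediate
41 | CNP0315847.1, (1R,2S,8S,9R,12R,13S) in the labels used here | COC(=O)[C@]1(C)[C@@H]2C=CC3=CO[C@@H](OC(=O)CC(C)C)[C@@H]4CC[C@@H]1[C@]34C2 | target

## Step count and least certain steps

Total step count: 26. Longest linear sequence: 26 steps. The route is linear from 1; compounds 3, 7, 10, 18 and 39 are purchased.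

**Step 14 (key step).**
- *Risk.* The most likely weakness is poor facial discrimination. Once iodobenzene has left, the oxygen on C14 is hardly larger than the methoxy oxygen on C5, so the preference for H9 next to C14 may be small and material is lost to the wrong diastereomeric series.
- *Further leaks.* These are capture of the ring cation at C4 by acetate or solvent, proton loss from the C1 cation, and attack of the silyl ether oxygen of the C1 arm on C3 with loss of the silyl group, for which the geometry is good.
- *Fallback.* Oxidation and cyclisation are separated. From 23, Wessely oxidation with Pb(OAc)4 (CH2Cl2, −20 °C) would give the o-quinol acetate F1 (acetoxy group on C13, both epimers). F1 is purified and then ionised without any oxidant at −40 °C in CH2Cl2/(CF3)2CHOH with catalytic BF3·OEt2. The cation then forms exactly at C13, at a temperature where rotamer preferences count for more and without excess acetate. The cycloaddition rejoins the route at 26.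

**Step 26.**
- *Risk.* Tautomerisation of the β,γ-unsaturated aldehyde into the conjugated C4=C5 enal may outrun ring closure, because the conjugated form is the thermodynamic sink of the open chain. Direct O-acylation of open-chain enolates at C6 or C8 may also compete with acylation of 40.
- *Fallback.* Ring A is closed at the saturated stage, where no dienol is needed. From 38, treatment with 39 and catalytic Sc(OTf)3 (CH2Cl2, 0 °C) would give the cyclic bis(isovaleryloxy) acetal F2, a 2,6-diacyloxytetrahydropyran of the kind formed by 1,5-dialdehydes with anhydrides. Me3SiOTf and iPr2NEt (−78 to 0 °C) then ionise the C6 acyloxy group and remove the allylic C5–H. One molecule of acid is lost towards the conjugated dienol ether, and the route is rejoined at 41.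

**Step 17.**
- *Risk.* The C14 radical is homoallylic to the β-carbon C3 of the enone. Closure to a cyclopropylcarbinyl radical and vinyl migration to a bicyclo[3.3.0] skeleton, or stannane reduction of the enone, may compete with hydrogen abstraction.
- *Fallback.* The alkene is masked. From 27, thiophenol and catalytic Et3N add to C3 from the exo face to give the β-phenylthio ketone F3. Thioacylation as in step 16 gives the thionocarbonate F4. The stannane reduction, now with no C=C bond near C14, gives the sulfide F5. One equivalent of mCPBA at −78 °C gives the sulfoxide F6, and warming in toluene (syn elimination) restores C3=C4 and rejoins the route at 29.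

**Step 18.**
- *Risk.* The C5 carbonyl is flanked by quaternary C13 and by the CH2OTBDPS arm, so betaine formation may be too slow and the ylide may decompose first.
- *Fallback.* From 29, MeLi with CeCl3 (THF, −78 °C), a much smaller nucleophile, adds 1,2 to give the tertiary allylic alcohol F7. Dehydration with the Burgess reagent (toluene, 50 °C) can take only a methyl hydrogen, because C13 is quaternary and C4 is vinylic, and it leads to 30.

**Step 13.**
- *Risk.* Partial loss of the primary allylic TBS group may accompany cleavage of the MOM ether, since both respond to silyl Lewis acids.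
- *Fallback.* The phenol is released earlier, on an acid-stable substrate. From 19, HCl in EtOH (40 °C) gives the phenol ester F8. iBu2AlH (3.3 equiv, −78 °C) gives the phenol allylic alcohol F9. tBuMe2SiCl (2.5 equiv) and imidazole give the bis(tert-butyldimethylsilyl) compound F10. K2CO3 in MeOH at rt cleaves only the aryl silyl ether and rejoins the route at 23. This costs one step more than the main line.

## Further compounds

F1 | step 14 | 6-acetoxy-5-methoxy-6-alkylcyclohexa-2,4-dienone (o-quinol acetate, C13 epimers) | COC1=CC=CC(=O)C1(OC(C)=O)[C@H](CO[Si](c1ccccc1)(c1ccccc1)C(C)(C)C)CC/C=C(\C)CO[Si](C)(C)C(C)(C)C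
F2 | step 26 | cyclic C6,C8-bis(3-methylbutanoyloxy) acetal (C5 and C6 mixtures) | COC(=O)[C@]1(C)[C@@H]2C=CC3C(OC(=O)CC(C)C)O[C@@H](OC(=O)CC(C)C)[C@@H]4CC[C@@H]1[C@]34C2
F3 | step 17 | 3-exo-phenylthio ketone from 27 | CC(C)(C)[Si](C)(C)OC[C@]1(C)[C@@H]2[C@@H](Sc4ccccc4)CC(=O)[C@@]3([C@H](CO[Si](c4ccccc4)(c4ccccc4)C(C)(C)C)CC[C@@H]13)[C@@H]2O
F4 | step 17 | O-phenyl thionocarbonate of F3 | CC(C)(C)[Si](C)(C)OC[C@]1(C)[C@@H]2[C@@H](Sc4ccccc4)CC(=O)[C@@]3([C@H](CO[Si](c4ccccc4)(c4ccccc4)C(C)(C)C)CC[C@@H]13)[C@@H]2OC(=S)Oc4ccccc4
F5 | step 17 | deoxygenated phenylthio ketone (C14 = CH2) | CC(C)(C)[Si](C)(C)OC[C@]1(C)[C@@H]2[C@@H](Sc4ccccc4)CC(=O)[C@@]3([C@H](CO[Si](c4ccccc4)(c4ccccc4)C(C)(C)C)CC[C@@H]13)C2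
F6 | step 17 | sulfoxide of F5 (sulfur epimers) | CC(C)(C)[Si](C)(C)OC[C@]1(C)[C@@H]2[C@@H](S(=O)c4ccccc4)CC(=O)[C@@]3([C@H](CO[Si](c4ccccc4)(c4ccccc4)C(C)(C)C)CC[C@@H]13)C2
F7 | step 18 | C5 tertiary allylic alcohol (CH3 exo) | CC(C)(C)[Si](C)(C)OC[C@]1(C)[C@@H]2C=C[C@](C)(O)[C@@]3([C@H](CO[Si](c4ccccc4)(c4ccccc4)C(C)(C)C)CC[C@@H]13)C2
F8 | step 13 | ethyl (2E,6R)-7-[(tert-butyldiphenylsilyl)oxy]-6-(2-hydroxy-6-methoxyphenyl)-2-methylhept-2-enoate | COc1cccc(O)c1[C@H](CO[Si](c1ccccc1)(c1ccccc1)C(C)(C)C)CC/C=C(\C)C(=O)OCC
F9 | step 13 | 2-{(2R,5E)-1-[(tert-butyldiphenylsilyl)oxy]-7-hydroxy-6-methylhept-5-en-2-yl}-3-methoxyphenol | COc1cccc(O)c1[C@H](CO[Si](c1ccccc1)(c1ccccc1)C(C)(C)C)CC/C=C(\C)CO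
F10 | step 13 | aryl and allyl bis(tert-butyldimethylsilyl) ether of F9 | COc1cccc(O[Si](C)(C)C(C)(C)C)c1[C@H](CO[Si](c1ccccc1)(c1ccccc1)C(C)(C)C)CC/C=C(\C)CO[Si](C)(C)C(C)(C)C
A1 | alternative 1 | monocyclic trienal with E-enol isovalerate (C5=C13 geometry open) | COC(=O)[C@]1(C)[C@H](C=C)CC(=C(C=C)C=O)[C@H]1CC/C=C/OC(=O)CC(C)C
A2 | alternative 1 | tricyclic divinyl acyloxy acetal (rings A, B, C) | COC(=O)[C@]1(C)[C@H](C=C)C[C@@]23C(C=C)=CO[C@@H](OC(=O)CC(C)C)[C@@H]2CC[C@@H]13
A3 | alternative 2 | bicyclic enyne vinyl ester (rings B, C) | COC(=O)[C@]1(C)[C@H](C=C)C[C@@]2(C#C)[C@H](C(=O)OC=C)CC[C@@H]12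
A4 | alternative 2 | tetracyclic enol lactone (C8 carbonyl) | COC(=O)[C@]1(C)[C@@H]2C=CC3=COC(=O)[C@@H]4CC[C@@H]1[C@]34C2
A5 | alternative 3 | bridged seven-membered lactone (C1 epimers) | CC1C(=O)O[C@H]2C=CC[C@]3([C@H](CO[Si](C)(C)C(C)(C)C)CC[C@@H]13)[C@@H]2CO[Si](C)(C)C(C)(C)C
A6 | alternative 3 | tricyclic carboxylic acid (rings B, C, D) | OC(=O)[C@]1(C)[C@@H]2C=C[C@@H](CO[Si](C)(C)C(C)(C)C)[C@@]3([C@H](CO[Si](C)(C)C(C)(C)C)CC[C@@H]13)C2
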